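The earlier runs and the new flask are calculated from invented constants; scatter was added.

Per catalyst, Saturday's run had made more turnovers at 15.0 h than Monday's, 3.25 against 1.76, if we count J over loading. Two chemists disagree about what this means for oak and alder.

| flask | Z | Q | D | remark | time |
|---|---|---|---|---|---|
| Saturday's | 2 M | 0.60 equiv | 7.5 mol% | run made earlier |  |
| Monday's | 2 M | 0.60 equiv | 30 mol% | run made earlier |  |
| oak | 2.0 M | 0.600 equiv | 15 mol% |  | 15 h |
| alder | 2.0 M | 0.600 equiv | 15 mol% |  | 30 h |

| run | time / h | L / % | Z / % | J / % |
|---|---|---|---|---|
| Saturday's | 4.00 | 0.6 | 64.0 | 10.5 |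
| Saturday's | 8.00 | 0 | 45.7 | 16.2 |
| Saturday's | 12.0 | 0 | 33.0 | 20.6 |
| Saturday's | 15.0 | 0.3 | 26.1 | 24.4 |
| Monday's | 2.00 | 0.8 | 69.6 | 12.0 |
| Monday's | 5.00 | 0.9 | 43.3 | 29.9 |
| Monday's | 10.0 | 0 | 22.4 | 44.1 |
| Monday's | 15.0 | 0.1 | 13.9 | 52.8 |

(readings scatter by 1 percentage point)

- the earlier runs were read with a standard deviation of 1 percentage point

- which of these there is most of at the end, counted by the Z in it, oak (L / J / Z)
- which of these there is most of at the end, counted by the Z in it, alder (L / J / Z)
- final amount of the leader among these, as a percentage of the Z charged, in oak
- final amount of the leader among these, as a percentage of the Z charged, in alder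

The first chemist takes Saturday's count as a property of the catalyst. That puts J in oak at 48.8%. In alder, over twice the time, the count would be 6.51. Supposing that each turnover spends one Q, the charge allows 4.00 turnovers at this loading, so alder stops at the ceiling of 60.0%.

The second chemist, who is reckoning for herself here, treats the spending of Q as pseudo-first-order, with unspent Q decaying at a pace set by the concentration of D. Reading J as the Q spent, she takes the natural logarithm of Q charged over Q unspent and divides by D concentration and time. Saturday's run gives 0.232 /M/h and Monday's 0.236 /M/h, at loadings that differ by a factor of 4.00. Their mean, 0.234 /M/h, is her Q clock. It gives J of 39.0% in oak and 52.7% in alder.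

The forecast sides with her in numbers, though not in grounds. It starts from “The mass balance does not close” and gives J as the leader, with 37% in oak (range 33% to 42%) and 52% in alder (range 45% to 60%). Her clock stands higher than the forecast in oak and in alder.

The flasks give J as the leader in both: 39.9% in oak, with Z at 19.0%, and 51.2% in alder, with Z at 5.69%. Both values lie inside the forecast's ranges, and the first chemist's oak figure is 8.9 points too high.

    Q + D → E (k = 0.00750 /M/min)
    Z + E ⇌ L (K = 1.40 /M, k = 0.0120 /M/min)
    L → D + J (k = 0.200 /min)
    2 Z → G (k = 4.40 × 10⁻⁴ /M/min)

The first chemist's ceiling is not reached: left until 300 h, alder holds 56.6% of J, 3.4 points below it. Read from oak's result, the clock is 0.242 /M/h, beside 0.234 /M/h from the two runs. A neighbour of oak was charged with 0.50 M of Z, with the same equivalents and loadings, so the concentration of D charged is a quarter of oak's. Over 15 h the clock 0.234 /M/h gives it J of 13.9% of the Z charged, and that flask gave 14.4%.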